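The route rests on cutting the C3–C4 bond of ring A, so that ring B with C5 and C10 comes from (R)-carvone. The feature exploited is the gem-dimethyl quaternary carbon C4 beside the fusion methine C5: it equals carvone's isopropenyl group plus one hydrogen atom and one alkyl bond. In one operation a manganese hydride puts hydrogen on the isopropenyl CH2, and nickel joins the resulting tertiary C4 radical to the primary iodide carbon C3. This builds the quaternary centre and shuts ring A. The precursor is a carvone whose C10 carries a methyl group and, trans to the isopropenyl group, a 3-iodopropyl chain.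

Key step: step 5

Remark: labdane numbering is used in the discussion for all compounds (carvone C1 = C9, C2 = C8, C3 = C7, C4 = C6, C5 = C5, C6 = C10). α is the face of H-5 and β the face of the C10 methyl group. Systematic names keep their own locants.

Step 1
Reactants: 1 (R)-carvone
Product: 3 6-methylcarvone [(5R)-2,6-dimethyl-5-(prop-1-en-2-yl)cyclohex-2-en-1-one; epimer mixture at the new centre], via lithium dienolate 2 (not isolated)
Conditions: LiN(iPr)2, THF, −78 °C; MeI, −78 to 0 °C
Reagents that add atoms: iodomethane, CI
Why: Kinetic deprotonation at the α′ methylene (future C10) gives the cross-conjugated dienolate, whose SN2 methylation is a standard enolate alkylation; the new centre forms as an epimer mixture, which is harmless because step 2 makes this carbon planar again.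

Step 2
Reactants: 3 6-methylcarvone; 4 allyl bromide
Product: 6 (5S,6S)-6-allyl-2,6-dimethyl-5-(prop-1-en-2-yl)cyclohex-2-en-1-one (allyl trans to isopropenyl), via lithium enolate 5 (not isolated)
Conditions: LiN(iPr)2, THF/DMPU, −78 °C; allyl bromide, −78 °C to rt
Reagents that add atoms: none
Why: Second enolate alkylation: the tetrasubstituted enolate holds the neighbouring isopropenyl group pseudo-axial to avoid allylic strain, so the allylic bromide enters from the opposite face and sets C10 with the allyl chain trans and the methyl group cis to the isopropenyl group.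

Step 3
Reactants: 6 6-allyl-6-methylcarvone
Product: 8 (5S,6S)-6-(3-hydroxypropyl)-2,6-dimethyl-5-(prop-1-en-2-yl)cyclohex-2-en-1-one, via disiamylalkylborane 7 (not isolated)
Conditions: Sia2BH (from BH3·SMe2 and 2-methylbut-2-ene), THF, 0 °C; 30% H2O2, pH 7 phosphate buffer, 0 °C to rt
Reagents that add atoms: hydrogen peroxide, OO
Why: Hydroboration–oxidation: the bulky dialkylborane adds far faster to the monosubstituted allyl alkene (boron at the terminus) than to the 1,1-disubstituted isopropenyl group or the doubly flanked conjugated ketone, and the buffered peroxide work-up avoids Weitz–Scheffer epoxidation of the enone.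

Step 4
Reactants: 8 primary alcohol
Product: 9 (5S,6S)-6-(3-iodopropyl)-2,6-dimethyl-5-(prop-1-en-2-yl)cyclohex-2-en-1-one
Conditions: I2, PPh3, imidazole, CH2Cl2, 0 °C
Reagents that add atoms: iodine, II
Why: Appel-type iodination: the primary alkoxyphosphonium ion is displaced by iodide under neutral conditions that leave the enone, the isopropenyl group and both stereocentres untouched.

Step 5
Reactants: 9 6-methyl-6-(3-iodopropyl)carvone
Product: 10 (4aS,8aS)-2,5,5,8a-tetramethyl-4a,5,6,7,8,8a-hexahydronaphthalen-1(4H)-one (trans-fused 11-nordrim-7-en-9-one)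
Conditions: Mn(dpm)3 (20 mol %), Ni(acac)2 (5 mol %), PhSiH3 (syringe pump), K2CO3, (CF3)2CHOH (additive), ClCH2CH2Cl/propylene carbonate, degassed, 0.01 M, rt
Reagents that add atoms: none
Why: Proposed new method: a manganese hydride formed from Mn(dpm)3 and PhSiH3 transfers a hydrogen atom to the terminal CH2 of the isopropenyl group, which writes the second C4 methyl group and leaves the tertiary C4 radical; low-valent nickel takes up the primary C3–I bond and this radical, and the resulting trivalent dialkylnickel forms the C3–C4 bond by reductive elimination. The closest known reaction type is the intermolecular manganese/nickel dual-catalysed Markovnikov hydroalkylation of 1,1-disubstituted alkenes with unactivated primary alkyl iodides to quaternary carbons; only the tethering of the two partners is new. Ring A (six-membered) closes by C(sp3)–C(sp3) reductive elimination from a seven-membered nickelacycle and not by radical addition to a π bond, so no exo/endo question arises, and high dilution keeps the coupling intramolecular. No stereocentre is created, since C4 ends with two methyl groups; the trans fusion follows from C5 and C10 as they stand in 9, where the isopropenyl and iodopropyl groups can both sit equatorial within bonding distance. The selectivity needed is hydrogen-atom transfer to the isopropenyl group rather than to the enone: the former offers an unhindered, electron-neutral =CH2 terminus, the latter a trisubstituted, electron-poor alkene whose acceptor carbon C7 is internal, and slow dosing of the silane holds conjugate reduction back. The C4 radical has no π acceptor in reach (attack on C7 or C9 would give four-membered rings), so it should live long enough to be captured by nickel.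

Step 6
Reactants: 10 bicyclic enone
Product: 11 9β,11-epoxydrim-7-ene (spiro-oxirane at C9; oxygen β, CH2 α)
Conditions: Me3SI, NaH, DMSO/THF, 0 °C; then 10, 0 °C to rt
Reagents that add atoms: trimethylsulfonium iodide, C[S+](C)C.[I-]
Why: Corey–Chaykovsky epoxidation: the unstabilised sulfonium ylide adds irreversibly 1,2 to the enone carbonyl from the α face, anti to the axial C10 methyl group, and the betaine closes to the spiro-epoxide; this C9 centre is provisional because step 7 re-forms it.

Step 7
Reactants: 11 vinyl spiro-epoxide
Product: 12 drim-7-en-11-al (9αH, formyl group β and equatorial)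
Conditions: BF3·OEt2 (0.3 equiv), CH2Cl2, −78 °C, short contact; Et3N quench; used at once
Reagents that add atoms: none
Why: Meinwald rearrangement: the Lewis acid opens the tertiary allylic C9–O bond and a hydride migrates from C11 to the α face of C9, anti to the departing β oxygen, which places the formyl group equatorial as in the more stable epimer, while low temperature and a non-nucleophilic counter-ion keep the alkene out of conjugation.

Step 8
Reactants: 12 drim-7-en-11-al
Product: 13 13,14,15,16-tetranorlabda-7,11-diene (9β-vinyl, 9αH)
Conditions: Ph3PCH3Br, KOtBu, THF, 0 °C; then 12, −78 to 0 °C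
Reagents that add atoms: methyltriphenylphosphonium bromide, C[P+](c1ccccc1)(c1ccccc1)c1ccccc1.[Br-]
Why: Wittig methylenation: the non-stabilised ylide adds to the aldehyde faster than it enolises it at low temperature, so the C9 configuration and the position of the C7–C8 alkene are retained.

Step 9
Reactants: 13 9β-vinyl diene; 14 3-bromofuran-2(5H)-one
Product: 16 labda-7,13-dien-16,15-olide, via B-alkyl-9-BBN 15 (not isolated)
Conditions: 9-BBN, THF, rt to 40 °C; then 14, PdCl2(dppf), AsPh3, Cs2CO3, DMF/H2O, rt
Reagents that add atoms: none
Why: 9-BBN takes only the monosubstituted C11–C12 alkene (boron at C12) and leaves the trisubstituted ring alkene, and the B-alkyl Suzuki–Miyaura coupling forms C12–C13 in the way established for α-halo-α,β-unsaturated carbonyl partners under mild carbonate conditions.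

Step 10
Reactants: 16 labda-7,13-dien-16,15-olide
Product: 17 6-oxolabda-7,13-dien-16,15-olide
Conditions: CrO3, 3,5-dimethylpyrazole, CH2Cl2, −20 °C
Reagents that add atoms: chromium trioxide, O=[Cr](=O)=O
Why: Allylic oxidation with the CrO3–3,5-dimethylpyrazole complex: C6 is the only allylic methylene of the electron-rich ring alkene, the usual site in 7-ene drimanes and labdanes, and doing this oxidation while C17 is still a methyl group keeps the ring alkene clearly more reactive than the electron-poor butenolide.

Step 11
Reactants: 17 7-en-6-one
Product: 18 6β-hydroxylabda-7,13-dien-16,15-olide (axial alcohol, 6R)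
Conditions: NaBH4, CeCl3·7H2O, MeOH, −78 to −20 °C
Reagents that add atoms: none
Why: Luche reduction: 1,2-selective hydride delivery comes from the α face because the β face of C6 is closed by the syn-axial C10 and 4β methyl groups, which sets the 6β-alcohol, and the α-substituted butenolide is inert under these conditions.

Step 12
Reactants: 18 6β-alcohol; 19 tiglic acid
Product: 20 6α-tigloyloxylabda-7,13-dien-16,15-olide
Conditions: PPh3, DIAD, toluene, 0 °C to rt
Reagents that add atoms: none
Why: Mitsunobu esterification: the alkoxyphosphonium ion of the axial 6β-alcohol is displaced by tiglate from the open α face with inversion to the equatorial 6α-ester (6S), and because the β face of C6 is closed by two methyl groups an ion-pair variant would end on the same face.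

Step 13
Reactants: 20 6α-tiglate
Product: 22 6α-tigloyloxy-17-oxolabda-7,13-dien-16,15-olide (C17 enal), via 17-alcohol 21 (not isolated)
Conditions: SeO2 (2 equiv), 1,4-dioxane, 80 °C
Reagents that add atoms: selenium dioxide, O=[Se]=O
Why: Riley oxidation: the ene/[2,3]-sigmatropic sequence starts at the only alkene not conjugated to a carbonyl group, takes hydrogen from a substituent of its more substituted carbon C8 and there prefers the methyl group C17 (trans to C6) over the methine C9, as in 7-ene drimanes, and the primary allylic alcohol is oxidised on to the enal in the same flask without touching a stereocentre.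

Step 14
Reactants: 22 C17 enal
Product: 23 (5S,6S,9R,10R)-6α-tigloyloxylabda-7,13-dien-16,15-olid-17-oic acid (CNP0245290.2)
Conditions: NaClO2, NaH2PO4, 2-methylbut-2-ene, t-BuOH/H2O, 0 °C to rt
Reagents that add atoms: sodium chlorite, [Na+].[O-]Cl=O
Why: Pinnick oxidation: chlorous acid converts the enal into the acid under buffered conditions that leave the allylic tiglate, the butenolide and the C6 and C9 centres alone; placing this step last means the acid never needs a protecting group.

Compound list
1 | (R)-carvone | CC1=CC[C@H](CC1=O)C(C)=C | starting material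
2 | lithium cross-conjugated dienolate of carvone | CC1=CC[C@H](C=C1[O-])C(C)=C.[Li+] | intermediate
3 | 6-methylcarvone (epimer mixture at the methyl-bearing carbon) | O=C1C(C)=CC[C@@H](C(C)=C)C1C | intermediate
4 | allyl bromide | C=CCBr | starting material
5 | lithium enolate of 6-methylcarvone | [Li+].[O-]C1=C(C)[C@H](C(C)=C)CC=C1C | intermediate
6 | (5S,6S)-6-allyl-6-methylcarvone | O=C1C(C)=CC[C@@H](C(C)=C)[C@]1(C)CC=C | intermediate
7 | disiamyl[3-(carvon-6-yl)propyl]borane | O=C1C(C)=CC[C@@H](C(C)=C)[C@]1(C)CCCB(C(C)C(C)C)C(C)C(C)C | intermediate
8 | (5S,6S)-6-(3-hydroxypropyl)-6-methylcarvone | O=C1C(C)=CC[C@@H](C(C)=C)[C@]1(C)CCCO | intermediate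
9 | (5S,6S)-6-(3-iodopropyl)-6-methylcarvone | O=C1C(C)=CC[C@@H](C(C)=C)[C@]1(C)CCCI | intermediate
10 | trans-fused 11-nordrim-7-en-9-one (4aS,8aS) | O=C1C(C)=CC[C@H]2C(C)(C)CCC[C@]12C | intermediate
11 | 9β,11-epoxydrim-7-ene | C1C=C(C)[C@@]3(CO3)[C@@]2(C)CCCC(C)(C)[C@H]12 | intermediate
12 | drim-7-en-11-al (9αH) | C1C=C(C)[C@H](C=O)[C@@]2(C)CCCC(C)(C)[C@H]12 | intermediate
13 | 13,14,15,16-tetranorlabda-7,11-diene (9αH) | C1C=C(C)[C@H](C=C)[C@@]2(C)CCCC(C)(C)[C@H]12 | intermediate
14 | 3-bromofuran-2(5H)-one | O=C1OCC=C1Br | starting material
15 | 9-(13,14,15,16-tetranorlabd-7-en-12-yl)-9-borabicyclo[3.3.1]nonane | C1C=C(C)[C@H](CCB3C4CCCC3CCC4)[C@@]2(C)CCCC(C)(C)[C@H]12 | intermediate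
16 | labda-7,13-dien-16,15-olide | C1C=C(C)[C@H](CCC2=CCOC2=O)[C@@]2(C)CCCC(C)(C)[C@H]12 | intermediate
17 | 6-oxolabda-7,13-dien-16,15-olide | O=C1C=C(C)[C@H](CCC2=CCOC2=O)[C@@]2(C)CCCC(C)(C)[C@H]12 | intermediate
18 | 6β-hydroxylabda-7,13-dien-16,15-olide | O[C@@H]1C=C(C)[C@H](CCC2=CCOC2=O)[C@@]2(C)CCCC(C)(C)[C@H]12 | intermediate
19 | tiglic acid | C/C=C(\C)C(=O)O | starting material
20 | 6α-tigloyloxylabda-7,13-dien-16,15-olide | C/C=C(\C)C(=O)O[C@H]1C=C(C)[C@H](CCC2=CCOC2=O)[C@@]2(C)CCCC(C)(C)[C@H]12 | intermediate
21 | 17-hydroxy-6α-tigloyloxylabda-7,13-dien-16,15-olide | C/C=C(\C)C(=O)O[C@H]1C=C(CO)[C@H](CCC2=CCOC2=O)[C@@]2(C)CCCC(C)(C)[C@H]12 | intermediate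
22 | 6α-tigloyloxy-17-oxolabda-7,13-dien-16,15-olide | C/C=C(\C)C(=O)O[C@H]1C=C(C=O)[C@H](CCC2=CCOC2=O)[C@@]2(C)CCCC(C)(C)[C@H]12 | intermediate
23 | 6α-tigloyloxylabda-7,13-dien-16,15-olid-17-oic acid (5S,6S,9R,10R) | C/C=C(\C)C(=O)O[C@H]1C=C(C(=O)O)[C@H](CCC2=CCOC2=O)[C@@]2(C)CCCC(C)(C)[C@H]12 | target

Total step count: 14. Longest linear sequence: 14 steps from (R)-carvone 1 (fully linear; 4, 14 and 19 are bought).

Steps most likely to fail

1. Step 5.
- What may go wrong: hydrogen delivery to the enone instead of the isopropenyl group, reduction of the C–I bond before coupling, or 7-endo attack of a nickel-released C3 radical on the isopropenyl CH2.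
- Fallback: it uses known chemistry, sets out from alcohol 8 and comes back at enone 10. Dess–Martin oxidation of 8 would give the 3-oxopropyl ketone F1. Its unhindered aldehyde condenses with p-toluenesulfonyl hydrazide, while the crowded C9 ketone stays out, to give the N-tosylhydrazone F2. Fe(acac)3/PhSiH3 in THF/MeOH then generates the same C4 radical. This radical adds 6-exo to the C=N carbon C3, an established acceptor in hydrogen-atom-transfer couplings, and gives the cyclic N-alkyl-N′-tosylhydrazide F3. Warming in methanol with NaOAc expels sulfinate and dinitrogen, which leaves C3 as a methylene group, that is 10. The same C3–C4 bond is formed without nickel and without an alkyl halide.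

2. Step 12.
- What may go wrong: slow activation of the crowded axial alcohol, followed by loss of the activated oxygen through elimination toward C5 or through allylic ionisation with proton loss.
- Fallback: it sets out from 18 and comes back at 22, and it replaces inversion by thermodynamic control. Acylation with retention (tigloyl chloride, DMAP, pyridine, 50 °C) would give the 6β-tiglate F4. SeO2 as in step 13 would then give the 6β-tigloyloxy enal F5. In F5 the hydrogen at C6 is γ to the aldehyde, so dry HCl in CHCl3 can equilibrate C6 through the dienol. This is the way 6β-substituted 4-en-3-one steroids are turned into their 6α epimers. The axial ester, pressed against two syn-axial methyl groups, should drain into the equatorial 6α-ester 22.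

3. Step 13.
- What may go wrong: a sluggish ene reaction at an alkene deactivated by the neighbouring acyloxy group, competing allylic oxidation of the tiglate methyl groups under the forcing this invites, or further hydroxylation at C9.
- Fallback: it sets out from 18 and comes back at 22, and it carries a saturated placeholder ester through the oxidation. Mitsunobu inversion with the more acidic chloroacetic acid would give the 6α-chloroacetate F6. SeO2 would then give the 6α-chloroacetoxy enal F7. Thiourea/NaHCO3 in ethanol removes the chloroacetyl group to the 6α-hydroxy enal F8. The now equatorial alcohol is esterified with tiglic acid 19 under Yamaguchi conditions (2,4,6-trichlorobenzoyl chloride, Et3N, DMAP) to 22.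

Further compounds
F1 | step 5 | (5S,6S)-6-(3-oxopropyl)-6-methylcarvone | O=C1C(C)=CC[C@@H](C(C)=C)[C@]1(C)CCC=O
F2 | step 5 | N-tosylhydrazone of F1 | O=C1C(C)=CC[C@@H](C(C)=C)[C@]1(C)CC/C=N/NS(=O)(=O)c1ccc(C)cc1
F3 | step 5 | 3-(2-tosylhydrazinyl)-11-nordrim-7-en-9-one (C3 undefined) | O=C1C(C)=CC[C@H]2C(C)(C)C(NNS(=O)(=O)c3ccc(C)cc3)CC[C@]12C
F4 | step 12 | 6β-tigloyloxylabda-7,13-dien-16,15-olide | C/C=C(\C)C(=O)O[C@@H]1C=C(C)[C@H](CCC2=CCOC2=O)[C@@]2(C)CCCC(C)(C)[C@H]12
F5 | step 12 | 6β-tigloyloxy-17-oxolabda-7,13-dien-16,15-olide | C/C=C(\C)C(=O)O[C@@H]1C=C(C=O)[C@H](CCC2=CCOC2=O)[C@@]2(C)CCCC(C)(C)[C@H]12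
F6 | step 13 | 6α-chloroacetoxylabda-7,13-dien-16,15-olide | ClCC(=O)O[C@H]1C=C(C)[C@H](CCC2=CCOC2=O)[C@@]2(C)CCCC(C)(C)[C@H]12
F7 | step 13 | 6α-chloroacetoxy-17-oxolabda-7,13-dien-16,15-olide | ClCC(=O)O[C@H]1C=C(C=O)[C@H](CCC2=CCOC2=O)[C@@]2(C)CCCC(C)(C)[C@H]12
F8 | step 13 | 6α-hydroxy-17-oxolabda-7,13-dien-16,15-olide | O[C@H]1C=C(C=O)[C@H](CCC2=CCOC2=O)[C@@]2(C)CCCC(C)(C)[C@H]12
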